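In a one-step world each substrate lost stands as target, yet oak at 8.00 min has lost 44.2% of its substrate and shows 12.0% target. Other paths are open, then, and what I can read is how the runs behave.

| flask | substrate | partner | capture agent | remark | time |
|---|---|---|---|---|---|
| oak | 0.28 M | 3 equiv | 1 M | run made earlier |  |
| birch | 0.50 M | 3 equiv | 1 M | run made earlier |  |
| alder | 0.91 M | 3 equiv | 1 M | run made earlier |  |
| amber | 0.30 M | 3.00 equiv | 1.00 M |  | 15 min |
| ochre | 0.40 M | 3.00 equiv | 1.00 M |  | 15 min |
| red | 0.60 M | 3.00 equiv | 1.00 M |  | 15 min |
| green | 1.0 M | 3.00 equiv | 1.00 M |  | 15 min |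

- oak (time / min: target / %, substrate / %): 1.50: 3.3, 89.4; 3.00: 5.8, 79.7; 5.00: 8.5, 69.8; 6.00: 9.7, 64.3; 8.00: 12.0, 55.8
- birch (time / min: target / %, substrate / %): 1.50: 3.4, 89.7; 3.00: 5.4, 80.2; 5.00: 9.0, 69.4; 6.00: 10.1, 64.1; 8.00: 12.4, 55.7
- alder (time / min: target / %, substrate / %): 0.667: 1.1, 94.8; 2.00: 3.8, 86.0; 4.00: 7.3, 74.7; 5.00: 8.7, 69.7; 8.00: 12.2, 56.1

(standard deviation of a reading: 0.3 percentage points)

- the numbers in the tables scatter with a standard deviation of 0.3 percentage points
- "hardly changes" means that all values lie within two and a half points (for a concentration: within two and a half percent of the largest)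

- amount of target at the end, in percent of the substrate charged for amber, ochre, red, green, in this order
- the shape of the row from first to last (rises, then falls / hardly changes / rises all the way / falls all the way / falls, then rises)

Does the charge matter? Alder holds 3.25 times the substrate of oak, yet at 8.00 min their substrate readings differ by 0.3 percentage points and their target readings by 0.2 points, against a scatter of 0.3 points. So I join the two ends of the range and expect the same percentages between them, though green at 1.0 M lies beyond alder.

Where, then, does substrate stand at 15 min? One first-order curve serves the oak readings, and at 8.00 min in oak I read the loss constant, the logarithm of charged over left divided by the time, as 0.0729 min⁻¹. By this reading I expect 33.5% of the substrate left at 15 min.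

How much of the loss is target? In oak at 8.00 min the share is 0.271, which gives 18.1% from amber to green, a flat row. The share at 1.50 min in oak reads 0.311, higher, so target may be leaking and my figure may run high.

The forecast stands on the same ground, “percent yields should not depend on charge”, and gives 17%, 17%, 17%, 17%, hardly changes, a lower figure than mine.

The flasks give 16.7%, 16.7%, 16.7%, 16.7%, hardly changes, so my figure stands 1.4 points too high.

    substrate → target (k = 0.0221 min⁻¹)
    substrate → intermediate A (k = 0.0513 min⁻¹)
    intermediate A → side product (k = 0.0574 min⁻¹)
    partner + intermediate A ⇌ intermediate B (K = 1.20 L mol⁻¹, k = 0.140 L mol⁻¹ min⁻¹)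
    capture agent + intermediate B → trapped intermediate (k = 0.0124 L mol⁻¹ min⁻¹)
    target ⇌ isomer of the product (K = 13.0, k = 0.0214 min⁻¹)

In amber at 15.0 min target is made 2.09 times faster than it is used up, each step taken net, while substrate passes into intermediate A 2.3 times faster than into target, a selectivity factor. Amber holds 33.3% substrate at that time. On green at 7.50 min the loss constant gives 57.9% substrate left, and green holds 57.7%.

(The earlier runs and the new flask stem from a simulated flask on assumed constants; noise was put on by code.)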